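**Plan**

- Retrosynthesis: the acyl C–O bond at C1' is cut first. Ring B is then cut at C3–C4, C1–C2 and C1–C8a into an aryl(methoxy)carbene complex of zerovalent chromium (ring A plus C4), one CO ligand (C1) and a terminal alkyne (C3, C2 and the whole side chain). The alkyne is cut at C1'–C(alkyne) and at C2'=C3'.
- Enabling feature: ring B is a quinone in which C2 carries the side chain beside the C1 carbonyl, C3 carries H, and the C4 carbonyl sits on C4a of the 5,8-dioxygenated ring A. A terminal alkyne leaves exactly this pattern when it inserts between an aryl carbene carbon and CO and the resulting ketene closes on the free ortho carbon (C8a).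
- Forward order: the side chain is built first (cross-metathesis, silylation, asymmetric alkynylation, O-silylation, C-desilylation) and the carbene complex is made from bromohydroquinone. Ring B is then closed onto ring A, oxidised to the quinone, the MOM and silyl groups are removed, and the acyl group is joined last.
- Stereochemistry: C1' (R) comes from the ligand-controlled alkynylation of the enal and is carried through unchanged. The (R) centre of the acyl group comes from (R)-2-methylbutanoic acid. The E alkene comes from the cross-metathesis.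

Key step: step 8

Assumption: the (S,S)-ProPhenol–zinc catalyst is taken to add the alkynyl group to the Si face of the enal (3R carbinol), to be confirmed by MTPA ester analysis of the carbinol; (R)-2-methylbutanoic acid is taken as a purchasable single enantiomer.

**Route**

Step 1
Reactants: 1 2-bromobenzene-1,4-diol
Product: 2 2-bromo-1,4-bis(methoxymethoxy)benzene
Conditions: MOMCl, i-Pr2NEt, CH2Cl2, 0 °C to rt
Reagents that add atoms: chloromethyl methyl ether (MOMCl), COCCl
Why: Both phenols are O-alkylated by the α-chloro ether in the presence of a hindered amine (MOM ether formation), giving acetal groups that tolerate organolithium and chromium chemistry and that later sit peri to the quinone carbonyls, where chelation makes them easy to remove.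

Step 2
Reactants: 2 2-bromo-1,4-bis(methoxymethoxy)benzene; 3 hexacarbonylchromium
Product: 6 pentacarbonyl{[2,5-bis(methoxymethoxy)phenyl](methoxy)methylidene}chromium, via aryllithium 4 (not isolated), via lithium acylchromate 5 (not isolated)
Conditions: n-BuLi, THF, −78 °C; Cr(CO)6, −78 °C to rt; MeOTf, CH2Cl2, 0 °C to rt
Reagents that add atoms: methyl trifluoromethanesulfonate (MeOTf), COS(=O)(=O)C(F)(F)F
Why: Bromine–lithium exchange gives the ortho-alkoxy-stabilised aryllithium 4, which adds to a CO ligand of Cr(CO)6 to give acylchromate 5, and hard O-methylation of 5 with MeOTf gives the carbene complex of zerovalent chromium (classical Fischer carbene synthesis).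

Step 3
Reactants: 7 2-methylbut-3-en-2-ol; 8 (E)-but-2-enal (crotonaldehyde, 4 equiv)
Product: 9 (E)-4-hydroxy-4-methylpent-2-enal
Conditions: second-generation Hoveyda–Grubbs catalyst (2.5 mol%), CH2Cl2, 40 °C
Reagents that add atoms: none
Why: Ruthenium-catalysed olefin cross-metathesis joins the unprotected tertiary allylic alcohol to an excess of crotonaldehyde, two partners that homodimerise slowly, with loss of propene as driving force and the E enal as the thermodynamic product.

Step 4
Reactants: 9 (E)-4-hydroxy-4-methylpent-2-enal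
Product: 10 (E)-4-methyl-4-(triethylsilyloxy)pent-2-enal
Conditions: TESOTf, 2,6-lutidine, CH2Cl2, −78 to 0 °C
Reagents that add atoms: triethylsilyl trifluoromethanesulfonate (TESOTf), CC[Si](CC)(CC)OS(=O)(=O)C(F)(F)F
Why: The silyl triflate with a hindered pyridine base silylates the tertiary alcohol at low temperature, and since C4 is quaternary the enal has no γ-hydrogen from which a silyl dienol ether could form.

Step 5
Reactants: 10 (E)-4-methyl-4-(triethylsilyloxy)pent-2-enal; 11 ethynyltrimethylsilane (3 equiv)
Product: 12 (3R,4E)-6-methyl-6-(triethylsilyloxy)-1-(trimethylsilyl)hept-4-en-1-yn-3-ol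
Conditions: ZnMe2 (3 equiv), (S,S)-ProPhenol (10 mol%), Ph3PO (20 mol%), PhMe, 0–4 °C; aq NH4Cl
Reagents that add atoms: none
Why: The zinc alkynylide formed from 11 and ZnMe2 adds to the aldehyde inside the dinuclear zinc complex of (S,S)-ProPhenol, 2,6-bis{[(S)-2-(hydroxydiphenylmethyl)pyrrolidin-1-yl]methyl}-4-methylphenol (catalytic asymmetric alkynylation of an α,β-unsaturated aldehyde), the ligand directing attack to the Si face so that C3 is set as R, while the non-enolisable enal and its tertiary silyl ether are inert to the zinc reagents.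

Step 6
Reactants: 12 (3R,4E)-6-methyl-6-(triethylsilyloxy)-1-(trimethylsilyl)hept-4-en-1-yn-3-ol
Product: 13 (3R,4E)-3-(tert-butyldimethylsilyloxy)-6-methyl-6-(triethylsilyloxy)-1-(trimethylsilyl)hept-4-en-1-yne
Conditions: TBSCl, imidazole, DMF, rt
Reagents that add atoms: tert-butyldimethylsilyl chloride (TBSCl), CC(C)(C)[Si](C)(C)Cl
Why: This is the standard silylation of a secondary propargylic alcohol with the silyl chloride and imidazole, in which no bond to C3 is broken, so the configuration is retained.

Step 7
Reactants: 13 (3R,4E)-3-(tert-butyldimethylsilyloxy)-6-methyl-6-(triethylsilyloxy)-1-(trimethylsilyl)hept-4-en-1-yne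
Product: 14 (3R,4E)-3-(tert-butyldimethylsilyloxy)-6-methyl-6-(triethylsilyloxy)hept-4-en-1-yne
Conditions: K2CO3 (0.2 equiv), MeOH, 0 °C to rt
Reagents that add atoms: none
Why: Methoxide generated from K2CO3 in MeOH attacks the alkynyl silicon and the acetylide is protonated (protodesilylation of a C-silyl alkyne), a reaction to which silyl ethers of secondary and tertiary alcohols are inert at this temperature.

Step 8
Reactants: 6 pentacarbonyl{[2,5-bis(methoxymethoxy)phenyl](methoxy)methylidene}chromium (1.3 equiv); 14 (3R,4E)-3-(tert-butyldimethylsilyloxy)-6-methyl-6-(triethylsilyloxy)hept-4-en-1-yne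
Product: 16 2-[(1R,2E)-1-(tert-butyldimethylsilyloxy)-4-methyl-4-(triethylsilyloxy)pent-2-en-1-yl]-4-methoxy-5,8-bis(methoxymethoxy)naphthalen-1-ol, via tricarbonylchromium naphthol complex 15 (not isolated)
Conditions: THF (degassed, 0.05 M), 50 °C, Ar; then air, MeCN, rt
Reagents that add atoms: none
Why: Heating releases one CO from zerovalent chromium in 6, alkyne 14 coordinates and inserts into the Cr=C bond with its unsubstituted carbon bonded to the former carbene carbon (C3–C4), and a CO ligand then inserts to form the chromium-bound vinylketene (C1–C2). Ring B closes by 6π electrocyclisation of this aryl-conjugated vinylketene onto the free ortho carbon of the aryl group (C1–C8a), and tautomerisation of the cyclohexadienone gives the naphthol as its Cr(CO)3 complex 15, which air decomplexes to 16. The closest known reaction is the Dötz benzannulation of aryl(alkoxy)carbene chromium complexes with terminal alkynes, propargylic silyl ethers included. No stereocentre is created: C1' is a spectator under these neutral conditions, and the planar chirality of 15 disappears on decomplexation. The selectivity needed is the regiochemistry of insertion, secured by the large steric difference between the hydrogen and the branched silyloxy-bearing substituent of a terminal alkyne, which places that substituent on C2 next to the CO-derived C1; cyclisation has one site only because the other ortho position carries OMOM. The skipped alkene of 14 cannot trap the vinylcarbene, since that would require a bicyclobutane.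

Step 9
Reactants: 16 2-[(1R,2E)-1-(tert-butyldimethylsilyloxy)-4-methyl-4-(triethylsilyloxy)pent-2-en-1-yl]-4-methoxy-5,8-bis(methoxymethoxy)naphthalen-1-ol
Product: 17 2-[(1R,2E)-1-(tert-butyldimethylsilyloxy)-4-methyl-4-(triethylsilyloxy)pent-2-en-1-yl]-5,8-bis(methoxymethoxy)naphthalene-1,4-dione
Conditions: PhI(OAc)2, MeCN/H2O (3:1), 0 °C
Reagents that add atoms: water, O
Why: The naphthol exchanges onto trivalent iodine and is oxidised by two electrons to a phenoxenium-type cation that water captures at C4, the hemiketal then expels methanol to give the 1,4-quinone (hypervalent iodine oxidation of a para-methoxyphenol), and because the reagent needs a free phenol it leaves the MOM-protected ring A and the silyl ethers alone.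

Step 10
Reactants: 17 2-[(1R,2E)-1-(tert-butyldimethylsilyloxy)-4-methyl-4-(triethylsilyloxy)pent-2-en-1-yl]-5,8-bis(methoxymethoxy)naphthalene-1,4-dione
Product: 18 2-[(1R,2E)-1-(tert-butyldimethylsilyloxy)-4-methyl-4-(triethylsilyloxy)pent-2-en-1-yl]-5,8-dihydroxynaphthalene-1,4-dione
Conditions: MgBr2·OEt2, Me2S, CH2Cl2, 0 °C to rt; aq NH4Cl
Reagents that add atoms: none
Why: Magnesium held between each quinone carbonyl and the peri MOM oxygen activates the acetal for bromide attack at its CH2 group (chelation-assisted Lewis acid cleavage of aryl alkoxymethyl ethers), Me2S removes the bromomethyl methyl ether so that it cannot re-alkylate, and the bulky, non-chelating silyl ethers are not engaged.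

Step 11
Reactants: 18 2-[(1R,2E)-1-(tert-butyldimethylsilyloxy)-4-methyl-4-(triethylsilyloxy)pent-2-en-1-yl]-5,8-dihydroxynaphthalene-1,4-dione
Product: 19 5,8-dihydroxy-2-[(1R,2E)-1,4-dihydroxy-4-methylpent-2-en-1-yl]naphthalene-1,4-dione
Conditions: HF·pyridine, pyridine, THF, 0 °C to rt
Reagents that add atoms: none
Why: Buffered HF·pyridine cleaves the secondary TBS and tertiary TES ethers through formation of the strong Si–F bond under mildly acidic conditions that the base-sensitive naphthazarin tolerates, and no bond to C1' is touched.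

Step 12
Reactants: 19 5,8-dihydroxy-2-[(1R,2E)-1,4-dihydroxy-4-methylpent-2-en-1-yl]naphthalene-1,4-dione; 20 (R)-2-methylbutanoic acid (1.2 equiv)
Product: 21 (1R,2E)-1-(5,8-dihydroxy-1,4-dioxo-1,4-dihydronaphthalen-2-yl)-4-hydroxy-4-methylpent-2-en-1-yl (2R)-2-methylbutanoate
Conditions: DCC, DMAP (0.2 equiv), CH2Cl2, 0 °C to rt
Reagents that add atoms: none
Why: Steglich esterification acylates the secondary allylic alcohol in preference to the hindered tertiary alcohol and to the two peri-hydrogen-bonded naphthazarin phenols, as is usual for naphthazarins with a secondary side-chain alcohol such as shikonin, and under these cold, weakly basic conditions the α-centre of the acid should not epimerise, so both (R) centres are kept.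

**Compound list**

1 | 2-bromobenzene-1,4-diol (bromohydroquinone) | Oc1ccc(O)c(Br)c1 | starting material
2 | 2-bromo-1,4-bis(methoxymethoxy)benzene | COCOc1ccc(OCOC)c(Br)c1 | intermediate
3 | hexacarbonylchromium, Cr(CO)6 | O=C=[Cr](=C=O)(=C=O)(=C=O)(=C=O)=C=O | starting material
4 | [2,5-bis(methoxymethoxy)phenyl]lithium | [Li]c1cc(OCOC)ccc1OCOC | intermediate
5 | lithium pentacarbonyl{[2,5-bis(methoxymethoxy)phenyl](oxido)methylidene}chromate (acylchromate) | [Li+].[O-]C(c1cc(OCOC)ccc1OCOC)=[Cr](=C=O)(=C=O)(=C=O)(=C=O)=C=O | intermediate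
6 | pentacarbonyl{[2,5-bis(methoxymethoxy)phenyl](methoxy)methylidene}chromium | COCOc1ccc(OCOC)c(c1)C(OC)=[Cr](=C=O)(=C=O)(=C=O)(=C=O)=C=O | intermediate
7 | 2-methylbut-3-en-2-ol | CC(C)(O)C=C | starting material
8 | (E)-but-2-enal (crotonaldehyde) | C/C=C/C=O | starting material
9 | (E)-4-hydroxy-4-methylpent-2-enal | CC(C)(O)/C=C/C=O | intermediate
10 | (E)-4-methyl-4-(triethylsilyloxy)pent-2-enal | CC[Si](CC)(CC)OC(C)(C)/C=C/C=O | intermediate
11 | ethynyltrimethylsilane | C#C[Si](C)(C)C | starting material
12 | (3R,4E)-6-methyl-6-(triethylsilyloxy)-1-(trimethylsilyl)hept-4-en-1-yn-3-ol | O[C@H](/C=C/C(C)(C)O[Si](CC)(CC)CC)C#C[Si](C)(C)C | intermediate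
13 | (3R,4E)-3-(tert-butyldimethylsilyloxy)-6-methyl-6-(triethylsilyloxy)-1-(trimethylsilyl)hept-4-en-1-yne | CC(C)(C)[Si](C)(C)O[C@H](/C=C/C(C)(C)O[Si](CC)(CC)CC)C#C[Si](C)(C)C | intermediate
14 | (3R,4E)-3-(tert-butyldimethylsilyloxy)-6-methyl-6-(triethylsilyloxy)hept-4-en-1-yne | CC(C)(C)[Si](C)(C)O[C@H](/C=C/C(C)(C)O[Si](CC)(CC)CC)C#C | intermediate
15 | tricarbonylchromium complex of naphthol 16, Cr(CO)3 bound η6 to ring B, mixture of planar diastereomers (written as arene plus Cr(CO)3 fragment because η6 bonding has no SMILES form) | CC(C)(C)[Si](C)(C)O[C@H](/C=C/C(C)(C)O[Si](CC)(CC)CC)c1cc(OC)c2c(OCOC)ccc(OCOC)c2c1O.[Cr](=C=O)(=C=O)=C=O | intermediate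
16 | 2-[(1R,2E)-1-(tert-butyldimethylsilyloxy)-4-methyl-4-(triethylsilyloxy)pent-2-en-1-yl]-4-methoxy-5,8-bis(methoxymethoxy)naphthalen-1-ol | CC(C)(C)[Si](C)(C)O[C@H](/C=C/C(C)(C)O[Si](CC)(CC)CC)c1cc(OC)c2c(OCOC)ccc(OCOC)c2c1O | intermediate
17 | 2-[(1R,2E)-1-(tert-butyldimethylsilyloxy)-4-methyl-4-(triethylsilyloxy)pent-2-en-1-yl]-5,8-bis(methoxymethoxy)naphthalene-1,4-dione | CC(C)(C)[Si](C)(C)O[C@H](/C=C/C(C)(C)O[Si](CC)(CC)CC)C1=CC(=O)c2c(OCOC)ccc(OCOC)c2C1=O | intermediate
18 | 2-[(1R,2E)-1-(tert-butyldimethylsilyloxy)-4-methyl-4-(triethylsilyloxy)pent-2-en-1-yl]-5,8-dihydroxynaphthalene-1,4-dione | CC(C)(C)[Si](C)(C)O[C@H](/C=C/C(C)(C)O[Si](CC)(CC)CC)C1=CC(=O)c2c(O)ccc(O)c2C1=O | intermediate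
19 | 5,8-dihydroxy-2-[(1R,2E)-1,4-dihydroxy-4-methylpent-2-en-1-yl]naphthalene-1,4-dione | O[C@H](/C=C/C(C)(C)O)C1=CC(=O)c2c(O)ccc(O)c2C1=O | intermediate
20 | (R)-2-methylbutanoic acid | CC[C@@H](C)C(=O)O | starting material
21 | (1R,2E)-1-(5,8-dihydroxy-1,4-dioxo-1,4-dihydronaphthalen-2-yl)-4-hydroxy-4-methylpent-2-en-1-yl (2R)-2-methylbutanoate | CC[C@@H](C)C(=O)O[C@H](/C=C/C(C)(C)O)C1=CC(=O)c2c(O)ccc(O)c2C1=O | target

**Step count and risks**

Total step count: 12. Longest linear sequence: 10 steps (7 to 21, steps 3 to 12); the carbene branch (1 to 6) is 2 steps.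

Steps most likely to fail:

Step 8. The tetra-oxygenated, electron-rich naphthol may decay while it is freed from chromium in air and chromatographed, by over-oxidation or by loss of silanol through an ortho-quinone methide. Fallback: the free naphthol is no longer isolated. Setting out from 6 and 14, the annulation is run as a benzannulation–acylation (Ac2O, Et3N, THF, 55 °C), so that the phenol is captured as it forms. The compound isolated is then the air-stable 2-[(1R,2E)-1-(tert-butyldimethylsilyloxy)-4-methyl-4-(triethylsilyloxy)pent-2-en-1-yl]-4-methoxy-5,8-bis(methoxymethoxy)naphthalen-1-yl acetate F1. Methanolysis of F1 (K2CO3, degassed MeOH, 0 °C) releases 16 in metal-free solution. After neutralisation it is oxidised in the same flask with PhI(OAc)2 in MeCN/H2O, and the sequence comes back to the route at 17.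

Step 12. Site selectivity may be lost through acylation of a naphthazarin phenol, or the free naphthazarin may oligomerise under DMAP. Fallback: the acyl group is introduced while ring A is still protected, so that only a secondary and a tertiary alcohol compete. Setting out from 17, HF·pyridine (pyridine, THF) should give 2-[(1R,2E)-1,4-dihydroxy-4-methylpent-2-en-1-yl]-5,8-bis(methoxymethoxy)naphthalene-1,4-dione F2. Steglich acylation of F2 with 20 (DCC, DMAP, CH2Cl2, 0 °C) should give (1R,2E)-1-[5,8-bis(methoxymethoxy)-1,4-dioxo-1,4-dihydronaphthalen-2-yl]-4-hydroxy-4-methylpent-2-en-1-yl (2R)-2-methylbutanoate F3. Chelation-assisted cleavage of the two MOM ethers of F3 (MgBr2·OEt2, Me2S, CH2Cl2; the sulfide also keeps the free tertiary alcohol from being alkylated) comes back to the route at 21.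

Step 5. Facial selectivity of the zinc alkynylide addition may be insufficient for this γ-quaternary enal, which would carry a stereoisomer into every later compound. Fallback: C3 is set by reagent-controlled reduction of a ketone instead of by C–C bond formation. Setting out from 10 and 11, LiC≡CSiMe3 (from 11 and n-BuLi, THF, −78 °C) should give racemic (4E)-6-methyl-6-(triethylsilyloxy)-1-(trimethylsilyl)hept-4-en-1-yn-3-ol F4. Oxidation with MnO2 (CH2Cl2, rt) should give (4E)-6-methyl-6-(triethylsilyloxy)-1-(trimethylsilyl)hept-4-en-1-yn-3-one F5. Reduction of F5 with (R)-Alpine-Borane (B-isopinocampheyl-9-borabicyclo[3.3.1]nonane from (+)-α-pinene), which treats the slim alkynyl group as the small substituent of an alkynyl ketone, should give the (R)-carbinol and comes back to the route at 12.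

Further compounds
F1 | step 8 | 2-[(1R,2E)-1-(tert-butyldimethylsilyloxy)-4-methyl-4-(triethylsilyloxy)pent-2-en-1-yl]-4-methoxy-5,8-bis(methoxymethoxy)naphthalen-1-yl acetate | CC(C)(C)[Si](C)(C)O[C@H](/C=C/C(C)(C)O[Si](CC)(CC)CC)c1cc(OC)c2c(OCOC)ccc(OCOC)c2c1OC(C)=O
F2 | step 12 | 2-[(1R,2E)-1,4-dihydroxy-4-methylpent-2-en-1-yl]-5,8-bis(methoxymethoxy)naphthalene-1,4-dione | O[C@H](/C=C/C(C)(C)O)C1=CC(=O)c2c(OCOC)ccc(OCOC)c2C1=O
F3 | step 12 | (1R,2E)-1-[5,8-bis(methoxymethoxy)-1,4-dioxo-1,4-dihydronaphthalen-2-yl]-4-hydroxy-4-methylpent-2-en-1-yl (2R)-2-methylbutanoate | CC[C@@H](C)C(=O)O[C@H](/C=C/C(C)(C)O)C1=CC(=O)c2c(OCOC)ccc(OCOC)c2C1=O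
F4 | step 5 | racemic (4E)-6-methyl-6-(triethylsilyloxy)-1-(trimethylsilyl)hept-4-en-1-yn-3-ol | OC(/C=C/C(C)(C)O[Si](CC)(CC)CC)C#C[Si](C)(C)C
F5 | step 5 | (4E)-6-methyl-6-(triethylsilyloxy)-1-(trimethylsilyl)hept-4-en-1-yn-3-one | O=C(/C=C/C(C)(C)O[Si](CC)(CC)CC)C#C[Si](C)(C)C
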